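**Retrosynthetic overview**
1. Target 23 ⇐ 22 ⇐ 20: late unmasking of the α-methylene lactone (Mannich base) and of the C8 hydroxyl (TBS).
2. Key disconnection C3–C4: the ten-membered carbocycle is closed last, by an NHC-generated acyl anion (Breslow intermediate of the C3 aldehyde) adding to the C4 methyl ketone of seco keto-aldehyde 19. This sets C4.
3. C7–C8: indium allylation of the L-proline/PhNO α-aminoxylated (R)-citronellal (C9, C10) with 3-(bromomethyl)butenolide 11. This sets C7 and C8.
4. Butenolide 11 (C5, C6) comes from a Brown alkoxyallylboration of methacrolein, two esterifications and RCM.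
5. Ring order: γ-lactone first (step 5), ten-membered carbocycle last (step 12).

Assumption: (R)-2-methylbutanoic acid, allyl MOM ether and (+)-Ipc2BOMe are bought. This route is a paper design and has not been run.
Locants follow the target's ring: C1, C2 = CH2; C3 = C=O; C4 = C(OH)Me; C5 = CH–O-2-methylbutanoyl; C6 = lactone O–CH; C7 = ring fusion; C8 = CHOH; C9 = CH–O-isovaleryl; C10 = CHMe; C11/C12/C13 = lactone α-C, C=O, =CH2.

**Step 1**
Reactants: 1 allyl methoxymethyl ether; 2 methacrolein
Product: 4 (3S,4S)-4-(methoxymethoxy)-2-methylhexa-1,5-dien-3-ol, via allylborane 3 (not isolated)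
Conditions: s-BuLi, THF, −78 °C; (+)-Ipc2BOMe; BF3·OEt2; 2, −78 °C; then NaOH, H2O2, 0 °C → rt
Reagents that add atoms: none
Why: Brown asymmetric γ-alkoxyallylboration, in which the chelated (Z)-alkoxyallyl anion gives the (Z)-allylborane whose chair transition state delivers the syn (threo) diol monoether while the Ipc ligands from (−)-α-pinene choose the aldehyde face, setting C5 and C6.

**Step 2**
Reactants: 4 (3S,4S)-4-(methoxymethoxy)-2-methylhexa-1,5-dien-3-ol; 5 (R)-2-methylbutanoic acid
Product: 6 (3S,4S)-4-(methoxymethoxy)-2-methylhexa-1,5-dien-3-yl (2R)-2-methylbutanoate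
Conditions: DCC, DMAP (cat.), CH2Cl2, 0 °C → rt
Reagents that add atoms: none
Why: Steglich esterification of the only free hydroxyl (C5–OH) at low temperature with catalytic DMAP, which touches no stereocentre and keeps the α-centre of the acid intact.

**Step 3**
Reactants: 6 (3S,4S)-4-(methoxymethoxy)-2-methylhexa-1,5-dien-3-yl (2R)-2-methylbutanoate
Product: 7 (3S,4S)-4-hydroxy-2-methylhexa-1,5-dien-3-yl (2R)-2-methylbutanoate
Conditions: ZnBr2, n-PrSH, CH2Cl2, 0 °C → rt, 10 min; used crude
Reagents that add atoms: none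
Why: Lewis acid/thiol cleavage of the MOM acetal (ZnBr2 activates, the thiol traps the methoxymethyl cation) frees C6–OH fast enough under non-basic conditions that the neighbouring ester does not migrate.

**Step 4**
Reactants: 7 (3S,4S)-4-hydroxy-2-methylhexa-1,5-dien-3-yl (2R)-2-methylbutanoate; 8 2-(bromomethyl)acrylic acid
Product: 10 (3S,4S)-2-methyl-3-{[(2R)-2-methylbutanoyl]oxy}hexa-1,5-dien-4-yl 2-(bromomethyl)prop-2-enoate, via acid chloride 9 (not isolated)
Conditions: 8, (COCl)2, DMF (cat.), CH2Cl2, 0 °C → rt; then 7, 2,6-lutidine, CH2Cl2, −20 → 0 °C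
Reagents that add atoms: none
Why: Acyl chloride esterification with a hindered, non-nucleophilic base, so that the allylic bromide is not displaced, attaches the C11–C13 unit to C6–O.

**Step 5**
Reactants: 10 (3S,4S)-2-methyl-3-{[(2R)-2-methylbutanoyl]oxy}hexa-1,5-dien-4-yl 2-(bromomethyl)prop-2-enoate
Product: 11 (1S)-1-[(2S)-4-(bromomethyl)-5-oxo-2,5-dihydrofuran-2-yl]-2-methylprop-2-en-1-yl (2R)-2-methylbutanoate
Conditions: Hoveyda–Grubbs II (5 mol %), toluene (5 mM), 80 °C
Reagents that add atoms: none
Why: Ring-closing metathesis in which ruthenium loads on the monosubstituted C7 vinyl group and can only close onto the acrylate (the isopropenyl group would require a tetrasubstituted olefin), giving the γ-lactone with loss of ethene and leaving C6 untouched.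

**Step 6**
Reactants: 12 (R)-citronellal; 11 (1S)-1-[(2S)-4-(bromomethyl)-5-oxo-2,5-dihydrofuran-2-yl]-2-methylprop-2-en-1-yl (2R)-2-methylbutanoate
Product: 14 (1S)-1-[(2S,3R)-3-{(1R,2R,3R)-1-hydroxy-3,7-dimethyl-2-[(phenylamino)oxy]oct-6-en-1-yl}-4-methylidene-5-oxooxolan-2-yl]-2-methylprop-2-en-1-yl (2R)-2-methylbutanoate, via aminoxy aldehyde 13 (not isolated)
Conditions: 12, PhNO, L-proline (20 mol %), DMSO, rt, 30 min; then 11, In powder, NaI, THF/H2O, 0 °C → rt
Reagents that add atoms: nitrosobenzene, O=Nc1ccccc1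
Why: Proline enamine α-aminoxylation (O-selective nitroso aldol) sets C9 under catalyst control, and the one-pot Barbier-type indium allylation (SE2', a lactone homoenolate equivalent) then forms C7–C8 through a chair transition state of the ring-locked E-type allylindium attacking anti to the C6 side chain, which gives the trans-lactone (C7) and the C7/C8 relationship while the neutral aqueous medium keeps the free C8 alkoxide from translactonising.

**Step 7**
Reactants: 14 (Barbier adduct with free C8–OH)
Product: 15 C8-O-TBS ether of 14 (all stereocentres unchanged)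
Conditions: TBSOTf, 2,6-lutidine, CH2Cl2, −78 → 0 °C
Reagents that add atoms: TBSOTf, CC(C)(C)[Si](C)(C)OS(=O)(=O)C(F)(F)F
Why: Silylation of the only free hydroxyl with the reactive silyl triflate differentiates C8–O from C9–O; any N-silylation of the anilinooxy group is lost on work-up.

**Step 8**
Reactants: 15 C8-O-TBS ether of 14
Product: 16 C9 alcohol (15 with C9–O–NHPh cleaved to C9–OH)
Conditions: CuSO4·5H2O (30 mol %), MeOH, 0 °C
Reagents that add atoms: none
Why: Copper(II)-catalysed N–O bond cleavage of the anilinooxy group (disproportionation to alcohol and azobenzene) is neutral and leaves the silyl ether, the esters and the α-methylene lactone alone.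

**Step 9**
Reactants: 16 C9 alcohol
Product: 17 C9 isovalerate (C8-OTBS, C9-O-isovaleryl, C5-O-(R)-2-methylbutanoyl α-methylene lactone diene)
Conditions: (Me2CHCH2CO)2O, DMAP, pyridine, CH2Cl2, rt
Reagents that add atoms: isovaleric anhydride, CC(C)CC(=O)OC(=O)CC(C)C
Why: DMAP-catalysed acylation of the single free hydroxyl places the isovalerate regiospecifically on C9 because C8 is blocked, and acylation outruns silyl migration.

**Step 10**
Reactants: 17 C9 isovalerate
Product: 18 13-(dimethylamino)-11,13-dihydro derivative of 17 (C11 epimers, inconsequential)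
Conditions: Me2NH (2 M in THF), THF, 0 °C → rt
Reagents that add atoms: dimethylamine, CNC
Why: Aza-Michael addition to the α-methylene lactone (reversible Mannich-base masking) removes the only Stetter/carbene acceptor before the carbene step, with ester aminolysis being much slower.

**Step 11**
Reactants: 18 Mannich-base diene
Product: 19 seco keto-aldehyde (C3 aldehyde, C4 methyl ketone; otherwise as 18)
Conditions: O3, TFA (1.2 equiv), CH2Cl2/MeOH, −78 °C; Me2S; aq NaHCO3
Reagents that add atoms: ozone, [O-][O+]=O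
Why: Ozonolysis with reductive work-up cleaves the trisubstituted olefin to the C3 aldehyde and the 1,1-disubstituted olefin to the C4 methyl ketone in one operation, the amine being shielded as its trifluoroacetate salt.

**Step 12**
Reactants: 19 seco keto-aldehyde
Product: 20 13-(dimethylamino)-11,13-dihydro-8-O-TBS derivative of the target (ten-membered ring closed, C4 R)
Conditions: 2-(pentafluorophenyl)-6,7-dihydro-5H-pyrrolo[2,1-c][1,2,4]triazol-2-ium BF4 (30 mol %), iPr2NEt (30 mol %), CH2Cl2, slow addition to 1 mM, 35 °C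
Reagents that add atoms: none
Why: Proposed new method: a ten-membered-ring variant of the triazolylidene-catalysed intramolecular crossed aldehyde–ketone benzoin, in which the carbene adds to the unhindered C3 aldehyde to give the Breslow intermediate (acyl anion equivalent) that attacks the α-acyloxy-activated C4 ketone; the hindered tertiary α-ketol does not readily revert whereas aldehyde homo-benzoin is reversible, so high dilution should funnel material into the ring, and attack anti to the C5–O bond (polar Felkin–Anh, no chelating metal) gives (4R); the closest known reaction type is the NHC-catalysed intramolecular aldehyde–ketone benzoin that forms five- and six-membered tertiary α-ketols.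

**Step 13**
Reactants: 20 Mannich-base macrocycle
Product: 22 8-O-TBS ether of the target, via methiodide 21 (not isolated)
Conditions: MeI, THF, rt; then aq NaHCO3, CH2Cl2, rt
Reagents that add atoms: none
Why: Exhaustive N-methylation followed by mild-base E1cB (Hofmann-type) loss of trimethylamine regenerates the α-methylene lactone without disturbing the α-ketol or the esters.

**Step 14**
Reactants: 22 8-O-TBS ether of the target
Product: 23 (4R,5R,6S,7R,8R,9R,10R)-4,8-dihydroxy-9-(3-methylbutanoyloxy)-5-[(2R)-2-methylbutanoyloxy]-3-oxogermacr-11(13)-en-12,6-olide (CNP0269576.1)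
Conditions: HF·pyridine, pyridine, THF, 0 °C → rt
Reagents that add atoms: none
Why: Buffered fluoride desilylation frees C8–OH under non-basic conditions, so neither C9→C8 acyl migration nor translactonisation is provoked.

**Compound list**
1 | allyl methoxymethyl ether | C=CCOCOC | starting material
2 | methacrolein | CC(=C)C=O | starting material
3 | B-[(Z)-3-(methoxymethoxy)allyl]diisopinocampheylborane (Ipc from (−)-α-pinene) | COCO/C=C\CB([C@H]1C[C@H]2C[C@@H]([C@@H]1C)C2(C)C)[C@H]1C[C@H]2C[C@@H]([C@@H]1C)C2(C)C | intermediate (not isolated)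
4 | (3S,4S)-4-(methoxymethoxy)-2-methylhexa-1,5-dien-3-ol | COCO[C@H]([C@@H](O)C(C)=C)C=C | intermediate
5 | (R)-2-methylbutanoic acid | CC[C@@H](C)C(O)=O | starting material
6 | (3S,4S)-4-(methoxymethoxy)-2-methylhexa-1,5-dien-3-yl (2R)-2-methylbutanoate | COCO[C@H]([C@@H](OC(=O)[C@H](C)CC)C(C)=C)C=C | intermediate
7 | (3S,4S)-4-hydroxy-2-methylhexa-1,5-dien-3-yl (2R)-2-methylbutanoate | O[C@H]([C@@H](OC(=O)[C@H](C)CC)C(C)=C)C=C | intermediate
8 | 2-(bromomethyl)acrylic acid | C=C(CBr)C(O)=O | starting material
9 | 2-(bromomethyl)acryloyl chloride | C=C(CBr)C(Cl)=O | intermediate (not isolated)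
10 | (3S,4S)-2-methyl-3-{[(2R)-2-methylbutanoyl]oxy}hexa-1,5-dien-4-yl 2-(bromomethyl)prop-2-enoate | C=C(CBr)C(=O)O[C@H]([C@@H](OC(=O)[C@H](C)CC)C(C)=C)C=C | intermediate
11 | (1S)-1-[(2S)-4-(bromomethyl)-5-oxo-2,5-dihydrofuran-2-yl]-2-methylprop-2-en-1-yl (2R)-2-methylbutanoate | O=C1O[C@H]([C@@H](OC(=O)[C@H](C)CC)C(C)=C)C=C1CBr | intermediate
12 | (R)-citronellal | O=CC[C@H](C)CCC=C(C)C | starting material
13 | (2R,3R)-3,7-dimethyl-2-[(phenylamino)oxy]oct-6-enal | O=C[C@H](ONc1ccccc1)[C@H](C)CCC=C(C)C | intermediate (not isolated)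
14 | Barbier adduct: trans-α-methylene-γ-lactone with free C8–OH, C9–O–NHPh, C5 (R)-2-methylbutanoate, isopropenyl (C4) and prenyl-type (C3) olefins | C=C1C(=O)O[C@H]([C@@H](OC(=O)[C@H](C)CC)C(C)=C)[C@H]1[C@@H](O)[C@H](ONc1ccccc1)[C@H](C)CCC=C(C)C | intermediate
15 | C8-O-TBS ether of 14 | C=C1C(=O)O[C@H]([C@@H](OC(=O)[C@H](C)CC)C(C)=C)[C@H]1[C@@H](O[Si](C)(C)C(C)(C)C)[C@H](ONc1ccccc1)[C@H](C)CCC=C(C)C | intermediate
16 | C9 alcohol (C8-OTBS) | C=C1C(=O)O[C@H]([C@@H](OC(=O)[C@H](C)CC)C(C)=C)[C@H]1[C@@H](O[Si](C)(C)C(C)(C)C)[C@H](O)[C@H](C)CCC=C(C)C | intermediate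
17 | C9 isovalerate (C8-OTBS) | C=C1C(=O)O[C@H]([C@@H](OC(=O)[C@H](C)CC)C(C)=C)[C@H]1[C@@H](O[Si](C)(C)C(C)(C)C)[C@H](OC(=O)CC(C)C)[C@H](C)CCC=C(C)C | intermediate
18 | 13-(dimethylamino)-11,13-dihydro derivative of 17 (C11 not defined) | CN(C)CC1C(=O)O[C@H]([C@@H](OC(=O)[C@H](C)CC)C(C)=C)[C@H]1[C@@H](O[Si](C)(C)C(C)(C)C)[C@H](OC(=O)CC(C)C)[C@H](C)CCC=C(C)C | intermediate
19 | seco keto-aldehyde (C3 aldehyde, C4 methyl ketone) | CN(C)CC1C(=O)O[C@H]([C@@H](OC(=O)[C@H](C)CC)C(C)=O)[C@H]1[C@@H](O[Si](C)(C)C(C)(C)C)[C@H](OC(=O)CC(C)C)[C@H](C)CCC=O | intermediate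
20 | 13-(dimethylamino)-11,13-dihydro-8-O-TBS derivative of 23 | CN(C)CC1C(=O)O[C@H]2[C@H]1[C@@H](O[Si](C)(C)C(C)(C)C)[C@H](OC(=O)CC(C)C)[C@H](C)CCC(=O)[C@](C)(O)[C@@H]2OC(=O)[C@H](C)CC | intermediate
21 | trimethylammonium iodide (methiodide) of 20 | C[N+](C)(C)CC1C(=O)O[C@H]2[C@H]1[C@@H](O[Si](C)(C)C(C)(C)C)[C@H](OC(=O)CC(C)C)[C@H](C)CCC(=O)[C@](C)(O)[C@@H]2OC(=O)[C@H](C)CC.[I-] | intermediate (not isolated)
22 | 8-O-TBS ether of 23 | C=C1C(=O)O[C@H]2[C@H]1[C@@H](O[Si](C)(C)C(C)(C)C)[C@H](OC(=O)CC(C)C)[C@H](C)CCC(=O)[C@](C)(O)[C@@H]2OC(=O)[C@H](C)CC | intermediate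
23 | CNP0269576.1 | C=C1C(=O)O[C@H]2[C@H]1[C@@H](O)[C@H](OC(=O)CC(C)C)[C@H](C)CCC(=O)[C@](C)(O)[C@@H]2OC(=O)[C@H](C)CC | target

**Totals**
Total step count: 14. Longest linear sequence: 14 (steps 1–14; citronellal enters in the one-pot step 6).

**Three steps most likely to fail**

Step 12 (carbene ring closure). Ten-membered rings have the lowest effective molarity, the C4 face selectivity rests on substrate control, and the α-acyloxy ketone can epimerise at C5 or eliminate the C6 lactone oxygen under base.

Step 6 (aminoxylation/indium allylation). The α-aminoxy aldehyde is labile, its own facial bias may oppose the reagent, and the C8 alkoxide could translactonise. The fallback replaces the in situ organoindium by an isolable allylboron reagent with a closed transition state and no free alkoxide. It sets out from 11: Pd2(dba)3-catalysed borylation with B2pin2 gives the allylboronate F1. This is added to 13 (made from 12 as in step 6, after a quick extractive work-up) with Sc(OTf)3 (10 mol %) in CH2Cl2 at −40 → 0 °C; hydrolysis of the borate on work-up comes back to the route at 14.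

Step 5 (RCM to the bromomethyl butenolide). A trisubstituted, electron-poor olefin carrying an allylic bromide is a demanding RCM product. The fallback carries a plain acrylate through the ring closure and installs the CH2Br handle afterwards. It sets out from 7: acryloyl chloride/iPr2NEt gives the acrylate F2, RCM (Hoveyda–Grubbs II, toluene, 80 °C) gives the butenolide F3, and Morita–Baylis–Hillman hydroxymethylation (aq. HCHO, imidazole, THF) gives the hydroxymethyl butenolide F4. Appel bromination (CBr4, PPh3) then comes back to the route at 11.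

**Further compounds**
F1 | step 6 | allylboronate: 11 with CH2Br replaced by CH2–B(pin) | O=C1O[C@H]([C@@H](OC(=O)[C@H](C)CC)C(C)=C)C=C1CB1OC(C)(C)C(C)(C)O1
F2 | step 5 | acrylate ester of 7 | C=CC(=O)O[C@H]([C@@H](OC(=O)[C@H](C)CC)C(C)=C)C=C
F3 | step 5 | butenolide: 11 lacking the CH2Br group | O=C1O[C@H]([C@@H](OC(=O)[C@H](C)CC)C(C)=C)C=C1
F4 | step 5 | hydroxymethyl butenolide: 11 with CH2OH in place of CH2Br | O=C1O[C@H]([C@@H](OC(=O)[C@H](C)CC)C(C)=C)C=C1CO
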